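Abbreviations: TBS = tert-butyldimethylsilyl, TBDPS = tert-butyldiphenylsilyl. Atom labels: ring C1 (CH bearing the acetonyl chain C8–C10), C2 (ketone), C3 (bearing hydroxymethyl C11), C4 (alkene CH), C5 (CH2), C6 (quaternary; methyl C12 and the 4-methylpent-3-enyl chain C13–C18), C7 (CH bearing the enol-ester vinyl C19=C20).

## The problem

Target 29 is a single cyclohept-2-enone ring with five of its seven carbons substituted, so the task is to build a seven-membered ring and place four different side chains on it. C1, C7 and C6 are contiguous stereocentres, with the acetonyl chain, the C19 vinyl group and the C12 methyl all on one face and C6 quaternary. C6 and C7 cannot be corrected once made and must be set together. C1 lies α to the C2 ketone, so it can be set late under the influence of C7 and C6, and it can equally be lost by enolisation. The E enol ester is an acyl donor that will not survive strong base, nucleophiles or unbuffered fluoride. The C2/C9 1,4-diketone closes by aldol reaction in base, and the C15=C16 alkene is open to electrophiles, carbenes and radicals. The C2 ketone, the C3=C4 alkene and the C3 substituent together form a 2-substituted cyclohept-2-enone, which is a cyclohexanone enol derivative (ring C1–C2–C4–C5–C6–C7, enol double bond C2=C4) plus the single carbon C3. That six-membered ring, with C6 and C7 adjacent and C2 in a 1,4-relationship to C6, is the adduct of a 2-silyloxybutadiene and an α-methyl enal whose alkene geometry fixes the C6/C7 relationship.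

## Retrosynthesis

**C11–O and C20–O.** Target 29 is traced to its C11 TBDPS ether 28, and the enol ester C20–O bond is cut to give alkenyltrifluoroborate 26 and 3-methylbut-2-enoic acid 27. Acylating an aldehyde enolate would give no control of geometry, and adding the acid to an alkyne would favour the Z isomer. An oxidative copper coupling transfers the E geometry of a C19=C20–B bond unchanged. The forward step must tolerate the 1,4-diketone, and C11–OH must stay masked so that it neither competes for copper nor receives the acyl group.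

**C19=C20.** Trifluoroborate 26 comes from pinacol boronate 25, which is cut at the alkene into aldehyde 23 and the one-carbon reagent 24. A chromium-mediated boryl-olefination is chosen because it is E-selective and attacks aldehydes in the presence of ketones. Aldehyde 23 goes back through alcohol 22 to bis-silyl ether 21, which requires that the C19 TBS ether can be removed while the C11 TBDPS ether stays.

**Acetonyl chain and C1.** The C9 ketone of 21 is taken back to the terminal alkene of 20, because an acetonyl halide would be enolised by the C1 enolate, whereas an allyl group is inert until oxidised. Ketone 20 is the C1 epimer of 19, and 19 is cut at C1–C8 into enone 17 and allyl iodide 18. Two stages are needed because alkylation and protonation of the C1 enolate should both occur on the less hindered face, and only protonation then leaves the carbon chain cis to C19.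

**C3–C11.** Enone 17 is the silyl ether of alcohol 16, which is cut at C3–C11 into bromo enone 14 and stannane 15. The bromine on C3 is a ready-made handle, and the neutral coupling conditions suit a base-sensitive enone.

**C2–C3 and C3–C4 (key step).** Bromo enone 14 is cut at both bonds to C3 and the C2–C4 bond is restored, giving silyl enol ether 11 and bromoform 12 by way of dibromocyclopropane 13. Closing a seven-membered ring directly would cost entropy, and a diazoalkane homologation of the ketone would not distinguish C1 from C4 and would leave no halogen. The precursor is a cyclohexene whose only requirement is that the enol ether lies between C2 and C4. The forward reaction must favour the enol ether over the C15=C16 alkene.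

**C14–C15 and C13=C14.** The side chain of 11 is cut at C14–C15 into vinyl compound 8 and bromide 9 through borane 10, and 8 is cut at C13=C14 into aldehyde 6 and phosphonium salt 7. This is done before ring expansion because after it C2 is a ketone that the borane would reduce. The price is that the trisubstituted alkene is present in the key step.

**C5–C6 and C7–C1.** Aldehyde 6 is the Diels–Alder adduct of enal 3 and diene 5. A 2-silyloxy diene is preferred to a 1-alkoxy-3-silyloxy diene because its adduct is already the C2=C4 enol ether, so no enone has to be formed and reduced. The forward reaction must add to one face of a trisubstituted enal.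

**Building blocks.** Enal 3 comes from aldehyde 1 and ylide 2 by Wittig reaction, and diene 5 from butenone 4 by silylation.

## Roads not taken

Alternative 1: The cut is C1–C7. In the forward step Pd2(dba)3 (zerovalent palladium) with a chiral diphosphine would ionise one carboxylate of the allylic gem-bis(3-methylbut-2-enoate) in open-chain β-keto ester A1, and the C1 enolate would attack C7 in a 7-exo closure to give A2.
- Merits: the ring, the C7 stereocentre and the E enol ester arrive in one step. This would replace steps 12 to 16 of the chosen route, and in that respect it is clearly better.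
- Weak points: the enolate must attack the allyl terminus remote from oxygen, a carbon next to the quaternary C6, whereas such acyloxy-allyl complexes are normally attacked at the oxygen-bearing carbon. The seven-membered closure is slow and competes with elimination. A1 needs C6 as an isolated acyclic quaternary stereocentre and a Z C3=C4 alkene, and the acetonyl chain must still be added to a hindered β-keto ester and the ester removed with the enol ester present.
- Comparison: the chosen plan sets C6 and C7 together from alkene geometry in a cycloaddition and keeps the enol ester out of all basic steps. It pays with a longer end game.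

Alternative 2: The cut is C6–C7, with C2–C4 joined in the precursor. cis-Dialkenylcyclopropane A3, available in principle by asymmetric cyclopropanation with a catalyst such as Rh2(R-DOSP)4 (dirhodium tetrakis[(R)-N-(4-dodecylphenylsulfonyl)prolinate]), would undergo Cope rearrangement through a boat transition state to cycloheptadiene A4.
- Merits: the ring, the quaternary C6 and C7 are formed in one stereospecific pericyclic step, which is shorter and more secure for these two centres than the two C–C bond-forming steps of the chosen plan.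
- Weak points: for C19 to end up cis to C12, the homoprenyl chain must occupy the inward (Z) position of its alkene terminus, where it collides with the cyclopropane CH2 in the boat. Such Cope rearrangements need forcing conditions and compete with cyclopropane isomerisation. A4 also carries an ester carbon on C2 where oxygen is needed, C3 as a bare CH2, and a C4=C5 alkene in the wrong place.
- Comparison: the chosen ring expansion delivers the C2 ketone, the C3=C4 alkene and a C3 halogen exactly as required, whereas A4 would need several redox and transposition steps.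

Alternative 3: The cut is C1–C2. A chiral triazolium-derived N-heterocyclic carbene would convert the C2 aldehyde of A5 into an acyl anion equivalent that adds to C1 of the tethered E enone (7-exo-trig Stetter reaction) to give A6.
- Merits: the 1,4-diketone and the C1 stereocentre are made in one step under catalyst control. This is better than the chosen plan at C1, which relies on substrate-controlled protonation and spends three steps (9 to 11) on the acetonyl chain.
- Weak points: intramolecular Stetter reactions are well established for five- and six-membered rings and rare for seven, and here the acceptor carbon sits beside the congested C7/C6 pair. A5 again needs C6 and C7 from separate acyclic chemistry. A6 is saturated from C3 to C5, so the enone and C11 must be introduced by enolising towards C3 a ketone whose other α-carbon is the epimerisable C1.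
- Comparison: the chosen plan obtains the C3 functionality directly from the carbene carbon and its bromine, and it builds C6 and C7 in a ring.

Key step: step 6

Assumption: the sense of induction in step 3 is taken to follow the formyl C–H···O binding model for α-substituted enals. The route is written for the catalyst enantiomer that gives (1S,6S)-6, and the first assay checks the sense.

Assumption: stannane 15 and boronate 24 are treated as purchasable reagents.

## Route

Step 1
Reactants: 1 (TBS-oxy)acetaldehyde; 2 2-(triphenylphosphoranylidene)propanal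
Product: 3 (E)-2-methyl-4-(TBS-oxy)but-2-enal
Conditions: PhMe, 80 °C
Reagents that add atoms: none
Why: Wittig olefination with a formyl-stabilised ylide is reliably E-selective. The E geometry places the methyl group cis to CH2OTBS on the alkene, which later makes C12 and C19 cis on the ring.

Step 2
Reactants: 4 but-3-en-2-one
Product: 5 2-(TBS-oxy)buta-1,3-diene
Conditions: TBSOTf, Et3N, Et2O, 0 → 23 °C
Reagents that add atoms: tert-butyldimethylsilyl trifluoromethanesulfonate, CC(C)(C)[Si](C)(C)OS(=O)(=O)C(F)(F)F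
Why: Soft enolisation of the methyl ketone with O-silylation is the standard preparation of 2-silyloxy dienes.

Step 3
Reactants: 3 (E)-2-methyl-4-(TBS-oxy)but-2-enal; 5 2-(TBS-oxy)buta-1,3-diene
Product: 6 (1S,6S)-1-methyl-4-(TBS-oxy)-6-[(TBS-oxy)methyl]cyclohex-3-ene-1-carbaldehyde
Conditions: 1-(2-methylphenyl)-3,3-diphenyltetrahydro-1H,3H-pyrrolo[1,2-c][1,3,2]oxazaborole (20 mol %, enantiomer chosen for the configuration of 6), (CF3SO2)2NH (17 mol %), CH2Cl2, −78 → −40 °C; Et3N quench
Reagents that add atoms: none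
Why: Enantioselective Diels–Alder reaction of an α-substituted enal activated by a protonated chiral oxazaborolidine, a known catalytic cycloaddition of 2-silyloxybutadienes. The diene CH2 next to the silyloxy carbon bonds to the enal β-carbon, so the enol ether emerges between C2 and C4; suprafacial addition to the E alkene makes C12 and C19 cis, and the catalyst-shielded enal face fixes the absolute configuration at C6 and C7.

Step 4
Reactants: 6 (1S,6S)-1-methyl-4-(TBS-oxy)-6-[(TBS-oxy)methyl]cyclohex-3-ene-1-carbaldehyde; 7 methyltriphenylphosphonium bromide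
Product: 8 (4R,5S)-4-ethenyl-4-methyl-1-(TBS-oxy)-5-[(TBS-oxy)methyl]cyclohex-1-ene
Conditions: KOt-Bu, THF, 0 → 23 °C
Reagents that add atoms: none
Why: Wittig methylenation of a non-enolisable aldehyde on a quaternary carbon. The silyl enol ether and the silyl ether are inert to the ylide, and no stereocentre is at risk.

Step 5
Reactants: 8 (4R,5S)-4-ethenyl-4-methyl-1-(TBS-oxy)-5-[(TBS-oxy)methyl]cyclohex-1-ene; 9 1-bromo-2-methylprop-1-ene
Product: 11 (4S,5S)-4-methyl-4-(4-methylpent-3-en-1-yl)-1-(TBS-oxy)-5-[(TBS-oxy)methyl]cyclohex-1-ene, via B-alkyl-9-borabicyclo[3.3.1]nonane 10 (not isolated)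
Conditions: 9-BBN, THF, 23 → 50 °C; then 9, PdCl2(dppf), aq. K3PO4, DMF, 23 → 50 °C
Reagents that add atoms: none
Why: 9-BBN hydroborates the monosubstituted vinyl group anti-Markovnikov much faster than the trisubstituted silyl enol ether, and the B-alkyl Suzuki–Miyaura coupling then forms C14–C15. C2 is still masked as the enol ether, so there is no carbonyl for the borane to reduce.

Step 6
Reactants: 11 (4S,5S)-4-methyl-4-(4-methylpent-3-en-1-yl)-1-(TBS-oxy)-5-[(TBS-oxy)methyl]cyclohex-1-ene; 12 bromoform
Product: 14 (5S,6S)-2-bromo-5-methyl-5-(4-methylpent-3-en-1-yl)-6-[(TBS-oxy)methyl]cyclohept-2-en-1-one, via dibromocyclopropyl silyl ether 13 (not isolated)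
Conditions: CHBr3 (limiting, slow addition), KOt-Bu, pentane, −30 → 23 °C; then pyridine, PhMe, 60 °C
Reagents that add atoms: none
Why: α-Elimination of HBr from bromoform by KOt-Bu gives singlet dibromocarbene, which adds in a concerted [2+1] cheletropic fashion to the electron-rich C2=C4 enol ether of 11 and closes the three-membered ring of 13 (C2–C3 and C3–C4 form). In 13 the silyloxy oxygen on C2 assists ionisation of the endo C–Br bond while the cyclopropane opens in the disrotatory cyclopropyl-to-allyl sense, breaking C2–C4; the resulting silyloxy-stabilised 2-bromoallyl cation loses the silyl group to bromide or tert-butoxide and leaves the C2 ketone conjugated to the C3(Br)=C4 alkene. The seven-membered ring is therefore not closed by cyclisation but arises by electrocyclic enlargement of the fused bicyclo[4.1.0]heptane, so no medium-ring entropy is paid. The closest known reaction type is the dihalocarbene ring expansion of cyclic silyl enol ethers to 2-halocycloalk-2-enones. No stereocentre is created: the two new centres of 13 are destroyed on opening, either face of the enol ether converges on 14, and C6 and C7 are not touched by the hindered base. The site of insertion is fixed by the position of the enol ether, which the Diels–Alder step placed between C2 and C4. The selectivity that must be secured is for the oxygen-substituted alkene over the trisubstituted C15=C16 alkene; the higher nucleophilicity of the enol ether, bromoform as the limiting reagent and low temperature are relied on, and unreacted 11 is recycled.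

Step 7
Reactants: 14 (5S,6S)-2-bromo-5-methyl-5-(4-methylpent-3-en-1-yl)-6-[(TBS-oxy)methyl]cyclohept-2-en-1-one; 15 (tributylstannyl)methanol
Product: 16 (5S,6S)-2-(hydroxymethyl)-5-methyl-5-(4-methylpent-3-en-1-yl)-6-[(TBS-oxy)methyl]cyclohept-2-en-1-one
Conditions: Pd(PPh3)4, dioxane, 90 °C
Reagents that add atoms: none
Why: Stille coupling; the α-bromo enone is an activated alkenyl bromide for oxidative addition to zerovalent palladium, and the stannane transfers its hydroxymethyl group in preference to butyl. The neutral conditions spare the silyl ether, the enone and the side-chain alkene.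

Step 8
Reactants: 16 (5S,6S)-2-(hydroxymethyl)-5-methyl-5-(4-methylpent-3-en-1-yl)-6-[(TBS-oxy)methyl]cyclohept-2-en-1-one
Product: 17 (5S,6S)-2-[(TBDPS-oxy)methyl]-5-methyl-5-(4-methylpent-3-en-1-yl)-6-[(TBS-oxy)methyl]cyclohept-2-en-1-one
Conditions: TBDPSCl, imidazole, CH2Cl2, 0 → 23 °C
Reagents that add atoms: tert-butyl(chloro)diphenylsilane, CC(C)(C)[Si](Cl)(c1ccccc1)c1ccccc1
Why: Standard silylation of a primary allylic alcohol. The TBDPS ether outlasts the acid that later removes the C19 TBS ether and keeps C11–OH out of the enolate, oxidation and copper steps.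

Step 9
Reactants: 17 (5S,6S)-2-[(TBDPS-oxy)methyl]-5-methyl-5-(4-methylpent-3-en-1-yl)-6-[(TBS-oxy)methyl]cyclohept-2-en-1-one; 18 3-iodoprop-1-ene
Product: 19 (5S,6S,7S)-2-[(TBDPS-oxy)methyl]-5-methyl-5-(4-methylpent-3-en-1-yl)-7-(prop-2-en-1-yl)-6-[(TBS-oxy)methyl]cyclohept-2-en-1-one
Conditions: LDA, THF, −78 °C; then 18, DMPU, −78 → −40 °C
Reagents that add atoms: none
Why: Kinetic deprotonation of the enone at the α′ carbon C1 gives the cross-conjugated lithium enolate, which is C-allylated. Attack is expected anti to the C7 substituent, giving the trans isomer shown; any cis isomer formed is already 20, and both converge in step 10.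

Step 10
Reactants: 19 (5S,6S,7S)-2-[(TBDPS-oxy)methyl]-5-methyl-5-(4-methylpent-3-en-1-yl)-7-(prop-2-en-1-yl)-6-[(TBS-oxy)methyl]cyclohept-2-en-1-one
Product: 20 (5S,6S,7R)-2-[(TBDPS-oxy)methyl]-5-methyl-5-(4-methylpent-3-en-1-yl)-7-(prop-2-en-1-yl)-6-[(TBS-oxy)methyl]cyclohept-2-en-1-one
Conditions: LDA, THF, −78 °C; then 2,6-di-tert-butyl-4-methylphenol, −78 °C
Reagents that add atoms: none
Why: Epimerisation by enolate formation and kinetic C-protonation, the known route to cis-2,3-disubstituted cycloalkanones. Allylic strain with the C1 allyl group holds the C7 CH2OTBS group pseudoaxial, so the hindered phenol should deliver the proton to the opposite face of C1 and leave the allyl chain cis to C19.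

Step 11
Reactants: 20 (5S,6S,7R)-2-[(TBDPS-oxy)methyl]-5-methyl-5-(4-methylpent-3-en-1-yl)-7-(prop-2-en-1-yl)-6-[(TBS-oxy)methyl]cyclohept-2-en-1-one
Product: 21 (5S,6S,7R)-2-[(TBDPS-oxy)methyl]-5-methyl-5-(4-methylpent-3-en-1-yl)-7-(2-oxopropyl)-6-[(TBS-oxy)methyl]cyclohept-2-en-1-one
Conditions: PdCl2 (10 mol %), CuCl, O2 (1 atm), DMF/H2O 7:1, 23 °C
Reagents that add atoms: water, O
Why: Tsuji–Wacker oxidation; Markovnikov hydroxypalladation occurs only at the monosubstituted alkene, and the trisubstituted C15=C16 alkene and the enone are inert. The mildly acidic medium should not enolise C1.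

Step 12
Reactants: 21 (5S,6S,7R)-2-[(TBDPS-oxy)methyl]-5-methyl-5-(4-methylpent-3-en-1-yl)-7-(2-oxopropyl)-6-[(TBS-oxy)methyl]cyclohept-2-en-1-one
Product: 22 (5S,6S,7R)-2-[(TBDPS-oxy)methyl]-6-(hydroxymethyl)-5-methyl-5-(4-methylpent-3-en-1-yl)-7-(2-oxopropyl)cyclohept-2-en-1-one
Conditions: AcOH/THF/H2O 3:1:1, 23 °C
Reagents that add atoms: none
Why: Acid hydrolysis removes a primary TBS ether far faster than a TBDPS ether. A non-alcoholic medium avoids ketal formation at the two ketones.

Step 13
Reactants: 22 (5S,6S,7R)-2-[(TBDPS-oxy)methyl]-6-(hydroxymethyl)-5-methyl-5-(4-methylpent-3-en-1-yl)-7-(2-oxopropyl)cyclohept-2-en-1-one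
Product: 23 (1S,2S,7R)-5-[(TBDPS-oxy)methyl]-2-methyl-2-(4-methylpent-3-en-1-yl)-6-oxo-7-(2-oxopropyl)cyclohept-4-ene-1-carbaldehyde
Conditions: Dess–Martin periodinane, NaHCO3, CH2Cl2, 0 → 23 °C
Reagents that add atoms: none
Why: Dess–Martin oxidation under buffered, near-neutral conditions gives the aldehyde without enolising C7 or C1. The aldehyde is used at once.

Step 14
Reactants: 23 (1S,2S,7R)-5-[(TBDPS-oxy)methyl]-2-methyl-2-(4-methylpent-3-en-1-yl)-6-oxo-7-(2-oxopropyl)cyclohept-4-ene-1-carbaldehyde; 24 2-(dichloromethyl)-4,4,5,5-tetramethyl-1,3,2-dioxaborolane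
Product: 25 (5S,6S,7R)-2-[(TBDPS-oxy)methyl]-5-methyl-5-(4-methylpent-3-en-1-yl)-7-(2-oxopropyl)-6-[(E)-2-(4,4,5,5-tetramethyl-1,3,2-dioxaborolan-2-yl)ethenyl]cyclohept-2-en-1-one
Conditions: CrCl2, LiI, THF, 23 °C
Reagents that add atoms: none
Why: Takai–Utimoto boryl-olefination; the geminal dichromium species from 24 adds to the aldehyde and eliminates to the E alkenylboronate. The reagent is selective for aldehydes over the two ketones and is not basic.

Step 15
Reactants: 25 (5S,6S,7R)-2-[(TBDPS-oxy)methyl]-5-methyl-5-(4-methylpent-3-en-1-yl)-7-(2-oxopropyl)-6-[(E)-2-(4,4,5,5-tetramethyl-1,3,2-dioxaborolan-2-yl)ethenyl]cyclohept-2-en-1-one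
Product: 26 potassium trifluoro{(E)-2-[(1S,2S,7R)-5-[(TBDPS-oxy)methyl]-2-methyl-2-(4-methylpent-3-en-1-yl)-6-oxo-7-(2-oxopropyl)cyclohept-4-en-1-yl]ethenyl}borate
Conditions: KHF2 (aq.), MeOH, 23 °C
Reagents that add atoms: potassium hydrogen difluoride, [K+].F.[F-]
Why: Standard conversion of a pinacol boronate into the trifluoroborate. It removes pinacol, which retards copper couplings, and the alkyl TBDPS ether is stable to this reagent.

Step 16
Reactants: 26 potassium trifluoro{(E)-2-[(1S,2S,7R)-5-[(TBDPS-oxy)methyl]-2-methyl-2-(4-methylpent-3-en-1-yl)-6-oxo-7-(2-oxopropyl)cyclohept-4-en-1-yl]ethenyl}borate; 27 3-methylbut-2-enoic acid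
Product: 28 (E)-2-[(1S,2S,7R)-5-[(TBDPS-oxy)methyl]-2-methyl-2-(4-methylpent-3-en-1-yl)-6-oxo-7-(2-oxopropyl)cyclohept-4-en-1-yl]ethenyl 3-methylbut-2-enoate
Conditions: CuBr (20 mol %), DMAP, 4 Å MS, O2 (1 atm), CH2Cl2/MeCN, 40 °C
Reagents that add atoms: none
Why: Chan–Lam-type oxidative coupling of an alkenyltrifluoroborate with a carboxylic acid, a known route to enol esters. Transmetalation to copper and C–O reductive elimination from a trivalent copper carboxylate retain the alkene geometry, so the E boronate gives the E enol ester.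

Step 17
Reactants: 28 (E)-2-[(1S,2S,7R)-5-[(TBDPS-oxy)methyl]-2-methyl-2-(4-methylpent-3-en-1-yl)-6-oxo-7-(2-oxopropyl)cyclohept-4-en-1-yl]ethenyl 3-methylbut-2-enoate
Product: 29 (E)-2-[(1S,2S,7R)-5-(hydroxymethyl)-2-methyl-2-(4-methylpent-3-en-1-yl)-6-oxo-7-(2-oxopropyl)cyclohept-4-en-1-yl]ethenyl 3-methylbut-2-enoate
Conditions: HF·pyridine, pyridine, THF, 0 → 23 °C
Reagents that add atoms: none
Why: Buffered acidic fluoride cleaves the silyl ether without the basicity that would transfer the enol ester acyl group, close the 1,4-diketone by aldol reaction or epimerise C1.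

## Compound list

1 | (TBS-oxy)acetaldehyde | O=CCO[Si](C)(C)C(C)(C)C | starting material
2 | 2-(triphenylphosphoranylidene)propanal | CC(C=O)=P(c1ccccc1)(c1ccccc1)c1ccccc1 | starting material
3 | (E)-2-methyl-4-(TBS-oxy)but-2-enal | C/C(C=O)=C\CO[Si](C)(C)C(C)(C)C | intermediate
4 | but-3-en-2-one | C=CC(C)=O | starting material
5 | 2-(TBS-oxy)buta-1,3-diene | C=CC(=C)O[Si](C)(C)C(C)(C)C | intermediate
6 | (1S,6S)-1-methyl-4-(TBS-oxy)-6-[(TBS-oxy)methyl]cyclohex-3-ene-1-carbaldehyde (methyl cis to CH2OTBS) | CC(C)(C)[Si](C)(C)OC1=CC[C@](C)(C=O)[C@@H](CO[Si](C)(C)C(C)(C)C)C1 | intermediate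
7 | methyltriphenylphosphonium bromide | C[P+](c1ccccc1)(c1ccccc1)c1ccccc1.[Br-] | starting material
8 | (4R,5S)-4-ethenyl-4-methyl-1-(TBS-oxy)-5-[(TBS-oxy)methyl]cyclohex-1-ene | CC(C)(C)[Si](C)(C)OC1=CC[C@](C)(C=C)[C@@H](CO[Si](C)(C)C(C)(C)C)C1 | intermediate
9 | 1-bromo-2-methylprop-1-ene | CC(C)=CBr | starting material
10 | 9-{2-[(1S,6S)-1-methyl-4-(TBS-oxy)-6-[(TBS-oxy)methyl]cyclohex-3-en-1-yl]ethyl}-9-borabicyclo[3.3.1]nonane | CC(C)(C)[Si](C)(C)OC1=CC[C@](C)(CCB2C3CCCC2CCC3)[C@@H](CO[Si](C)(C)C(C)(C)C)C1 | intermediate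
11 | (4S,5S)-4-methyl-4-(4-methylpent-3-en-1-yl)-1-(TBS-oxy)-5-[(TBS-oxy)methyl]cyclohex-1-ene | CC(C)(C)[Si](C)(C)OC1=CC[C@](C)(CCC=C(C)C)[C@@H](CO[Si](C)(C)C(C)(C)C)C1 | intermediate
12 | bromoform | BrC(Br)Br | starting material
13 | (3S,4S)-7,7-dibromo-4-methyl-4-(4-methylpent-3-en-1-yl)-1-(TBS-oxy)-3-[(TBS-oxy)methyl]bicyclo[4.1.0]heptane (cis-fused, either cyclopropane face) | CC(C)(C)[Si](C)(C)OC12C[C@H](CO[Si](C)(C)C(C)(C)C)[C@@](C)(CCC=C(C)C)CC1C2(Br)Br | intermediate
14 | (5S,6S)-2-bromo-5-methyl-5-(4-methylpent-3-en-1-yl)-6-[(TBS-oxy)methyl]cyclohept-2-en-1-one | O=C1C[C@H](CO[Si](C)(C)C(C)(C)C)[C@@](C)(CCC=C(C)C)CC=C1Br | intermediate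
15 | (tributylstannyl)methanol | CCCC[Sn](CO)(CCCC)CCCC | starting material
16 | (5S,6S)-2-(hydroxymethyl)-5-methyl-5-(4-methylpent-3-en-1-yl)-6-[(TBS-oxy)methyl]cyclohept-2-en-1-one | O=C1C[C@H](CO[Si](C)(C)C(C)(C)C)[C@@](C)(CCC=C(C)C)CC=C1CO | intermediate
17 | (5S,6S)-2-[(TBDPS-oxy)methyl]-5-methyl-5-(4-methylpent-3-en-1-yl)-6-[(TBS-oxy)methyl]cyclohept-2-en-1-one | O=C1C[C@H](CO[Si](C)(C)C(C)(C)C)[C@@](C)(CCC=C(C)C)CC=C1CO[Si](c1ccccc1)(c1ccccc1)C(C)(C)C | intermediate
18 | 3-iodoprop-1-ene | C=CCI | starting material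
19 | (5S,6S,7S)-2-[(TBDPS-oxy)methyl]-5-methyl-5-(4-methylpent-3-en-1-yl)-7-(prop-2-en-1-yl)-6-[(TBS-oxy)methyl]cyclohept-2-en-1-one (allyl trans to CH2OTBS) | C=CC[C@@H]1C(=O)C(CO[Si](c2ccccc2)(c2ccccc2)C(C)(C)C)=CC[C@](C)(CCC=C(C)C)[C@H]1CO[Si](C)(C)C(C)(C)C | intermediate
20 | (5S,6S,7R)-2-[(TBDPS-oxy)methyl]-5-methyl-5-(4-methylpent-3-en-1-yl)-7-(prop-2-en-1-yl)-6-[(TBS-oxy)methyl]cyclohept-2-en-1-one (allyl cis to CH2OTBS) | C=CC[C@H]1C(=O)C(CO[Si](c2ccccc2)(c2ccccc2)C(C)(C)C)=CC[C@](C)(CCC=C(C)C)[C@H]1CO[Si](C)(C)C(C)(C)C | intermediate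
21 | (5S,6S,7R)-2-[(TBDPS-oxy)methyl]-5-methyl-5-(4-methylpent-3-en-1-yl)-7-(2-oxopropyl)-6-[(TBS-oxy)methyl]cyclohept-2-en-1-one | CC(=O)C[C@H]1C(=O)C(CO[Si](c2ccccc2)(c2ccccc2)C(C)(C)C)=CC[C@](C)(CCC=C(C)C)[C@H]1CO[Si](C)(C)C(C)(C)C | intermediate
22 | (5S,6S,7R)-2-[(TBDPS-oxy)methyl]-6-(hydroxymethyl)-5-methyl-5-(4-methylpent-3-en-1-yl)-7-(2-oxopropyl)cyclohept-2-en-1-one | CC(=O)C[C@H]1C(=O)C(CO[Si](c2ccccc2)(c2ccccc2)C(C)(C)C)=CC[C@](C)(CCC=C(C)C)[C@H]1CO | intermediate
23 | (1S,2S,7R)-5-[(TBDPS-oxy)methyl]-2-methyl-2-(4-methylpent-3-en-1-yl)-6-oxo-7-(2-oxopropyl)cyclohept-4-ene-1-carbaldehyde | CC(=O)C[C@H]1C(=O)C(CO[Si](c2ccccc2)(c2ccccc2)C(C)(C)C)=CC[C@](C)(CCC=C(C)C)[C@H]1C=O | intermediate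
24 | 2-(dichloromethyl)-4,4,5,5-tetramethyl-1,3,2-dioxaborolane | ClC(Cl)B1OC(C)(C)C(C)(C)O1 | starting material
25 | (5S,6S,7R)-2-[(TBDPS-oxy)methyl]-5-methyl-5-(4-methylpent-3-en-1-yl)-7-(2-oxopropyl)-6-[(E)-2-(4,4,5,5-tetramethyl-1,3,2-dioxaborolan-2-yl)ethenyl]cyclohept-2-en-1-one | CC(=O)C[C@H]1C(=O)C(CO[Si](c2ccccc2)(c2ccccc2)C(C)(C)C)=CC[C@](C)(CCC=C(C)C)[C@H]1/C=C/B1OC(C)(C)C(C)(C)O1 | intermediate
26 | potassium trifluoro{(E)-2-[(1S,2S,7R)-5-[(TBDPS-oxy)methyl]-2-methyl-2-(4-methylpent-3-en-1-yl)-6-oxo-7-(2-oxopropyl)cyclohept-4-en-1-yl]ethenyl}borate | CC(=O)C[C@H]1C(=O)C(CO[Si](c2ccccc2)(c2ccccc2)C(C)(C)C)=CC[C@](C)(CCC=C(C)C)[C@H]1/C=C/[B-](F)(F)F.[K+] | intermediate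
27 | 3-methylbut-2-enoic acid | CC(C)=CC(=O)O | starting material
28 | (E)-2-[(1S,2S,7R)-5-[(TBDPS-oxy)methyl]-2-methyl-2-(4-methylpent-3-en-1-yl)-6-oxo-7-(2-oxopropyl)cyclohept-4-en-1-yl]ethenyl 3-methylbut-2-enoate | CC(=O)C[C@H]1C(=O)C(CO[Si](c2ccccc2)(c2ccccc2)C(C)(C)C)=CC[C@](C)(CCC=C(C)C)[C@H]1/C=C/OC(=O)C=C(C)C | intermediate
29 | (E)-2-[(1S,2S,7R)-5-(hydroxymethyl)-2-methyl-2-(4-methylpent-3-en-1-yl)-6-oxo-7-(2-oxopropyl)cyclohept-4-en-1-yl]ethenyl 3-methylbut-2-enoate | CC(=O)C[C@H]1C(=O)C(CO)=CC[C@](C)(CCC=C(C)C)[C@H]1/C=C/OC(=O)C=C(C)C | target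

## Step count and least certain steps

Total: 17 steps. Longest linear sequence: 16 steps (steps 1 and 3 to 17, from aldehyde 1); step 2 is a one-step side branch.

**Step 6 (key step).** The free carbene is only moderately selective, so cyclopropanation of the C15=C16 alkene and double addition may compete. Opening of 13 with loss of silyl may also stall.

The fallback sets out from 11 and uses a less reactive, more discriminating zinc carbenoid. Et2Zn and CH2I2 (Simmons–Smith reaction) would convert the enol ether into (3S,4S)-4-methyl-4-(4-methylpent-3-en-1-yl)-1-(TBS-oxy)-3-[(TBS-oxy)methyl]bicyclo[4.1.0]heptane F1. Oxidative opening with FeCl3 in DMF cleaves the same C2–C4 bond and gives (3S,4S)-6-chloro-4-methyl-4-(4-methylpent-3-en-1-yl)-3-[(TBS-oxy)methyl]cycloheptan-1-one F2. NaOAc in MeOH eliminates HCl to give (5S,6S)-5-methyl-5-(4-methylpent-3-en-1-yl)-6-[(TBS-oxy)methyl]cyclohept-2-en-1-one F3. A Morita–Baylis–Hillman reaction of F3 with aqueous formaldehyde and DMAP installs C11 and returns to the route at 16.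

**Step 3.** The trisubstituted enal may be too unreactive, so the diene may decompose or add in an open-chain Mukaiyama–Michael sense. Facial selectivity may also be poor.

The fallback sets out from 3 and puts the stereocontrol into a stoichiometric auxiliary on a more reactive diene.
- 4-Methoxybut-3-en-2-one and trans-2,5-diphenylpyrrolidine of the handedness that delivers (1R,6S)-F6 give (E)-4-(trans-2,5-diphenylpyrrolidin-1-yl)but-3-en-2-one F4.
- KHMDS and TBSCl convert it into trans-1-[(E)-3-(TBS-oxy)buta-1,3-dien-1-yl]-2,5-diphenylpyrrolidine F5.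
- Thermal Diels–Alder reaction of F5 with 3 in PhMe gives the amino cyclohexene carbaldehyde F6.
- Wittig methylenation gives the ethenyl analogue F7.
- Dilute HCl in THF hydrolyses the enol ether, eliminates the recoverable amine and gives (4S,5S)-4-ethenyl-4-methyl-5-[(TBS-oxy)methyl]cyclohex-2-en-1-one F8.
- Conjugate reduction with Li[HB(s-Bu)3] and trapping of the C2=C4 enolate with TBSOTf returns to the route at 8.

**Step 10.** The proton may not discriminate well between the faces of C1, and LDA may enolise the tertiary C1–H only slowly. Competing deprotonation at C5 would give an extended enolate that can expel the C11 silyloxy group.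

The fallback sets out from 17, bypasses 19 and moves control of C1 from the substrate to a catalyst. LiHMDS with TMEDA and then allyl chloroformate give allyl (5S,6S)-2-[(TBDPS-oxy)methyl]-5-methyl-5-(4-methylpent-3-en-1-yl)-6-[(TBS-oxy)methyl]cyclohepta-1,6-dien-1-yl carbonate F9. Decarboxylative Tsuji–Trost allylation with Pd2(dba)3 (zerovalent palladium) and the enantiomer of N,N'-bis(2-diphenylphosphinobenzoyl)cyclohexane-1,2-diamine that favours the cis product forms the C1–C8 bond under neutral conditions. This returns to the route at 20.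

**Step 16.** Transmetalation of the hindered alkenyl group may be slow, so protodeboronation may dominate. Prolonged warming with DMAP may also enolise C1 or start aldol closure of the 1,4-diketone.

The fallback sets out from 23 and reverses the roles of the partners. Takai olefination with CHI3 and CrCl2 gives (5S,6R,7R)-2-[(TBDPS-oxy)methyl]-6-[(E)-2-iodoethenyl]-5-methyl-5-(4-methylpent-3-en-1-yl)-7-(2-oxopropyl)cyclohept-2-en-1-one F10. Ullmann-type coupling of F10 with the caesium salt of 27 (CuI, trans-N,N'-dimethylcyclohexane-1,2-diamine, THF, 50 °C) forms the C20–O bond with retention of geometry and without added strong base. This returns to the route at 28.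

## Further compounds

F1 | step 6 | (3S,4S)-4-methyl-4-(4-methylpent-3-en-1-yl)-1-(TBS-oxy)-3-[(TBS-oxy)methyl]bicyclo[4.1.0]heptane | CC(C)(C)[Si](C)(C)OC12C[C@H](CO[Si](C)(C)C(C)(C)C)[C@@](C)(CCC=C(C)C)CC1C2
F2 | step 6 | (3S,4S)-6-chloro-4-methyl-4-(4-methylpent-3-en-1-yl)-3-[(TBS-oxy)methyl]cycloheptan-1-one | O=C1C[C@H](CO[Si](C)(C)C(C)(C)C)[C@@](C)(CCC=C(C)C)CC(Cl)C1
F3 | step 6 | (5S,6S)-5-methyl-5-(4-methylpent-3-en-1-yl)-6-[(TBS-oxy)methyl]cyclohept-2-en-1-one | O=C1C[C@H](CO[Si](C)(C)C(C)(C)C)[C@@](C)(CCC=C(C)C)CC=C1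
F4 | step 3 | (E)-4-(trans-2,5-diphenylpyrrolidin-1-yl)but-3-en-2-one (one enantiomer; auxiliary stereochemistry not shown in F4 to F7) | CC(=O)/C=C/N1C(c2ccccc2)CCC1c1ccccc1
F5 | step 3 | trans-1-[(E)-3-(TBS-oxy)buta-1,3-dien-1-yl]-2,5-diphenylpyrrolidine | C=C(O[Si](C)(C)C(C)(C)C)/C=C/N1C(c2ccccc2)CCC1c1ccccc1
F6 | step 3 | (1R,6S)-2-(trans-2,5-diphenylpyrrolidin-1-yl)-1-methyl-4-(TBS-oxy)-6-[(TBS-oxy)methyl]cyclohex-3-ene-1-carbaldehyde (amino carbon as formed) | CC(C)(C)[Si](C)(C)OC1=CC(N2C(c3ccccc3)CCC2c2ccccc2)[C@](C)(C=O)[C@@H](CO[Si](C)(C)C(C)(C)C)C1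
F7 | step 3 | ethenyl analogue of F6 (CH=CH2 in place of CHO) | CC(C)(C)[Si](C)(C)OC1=CC(N2C(c3ccccc3)CCC2c2ccccc2)[C@](C)(C=C)[C@@H](CO[Si](C)(C)C(C)(C)C)C1
F8 | step 3 | (4S,5S)-4-ethenyl-4-methyl-5-[(TBS-oxy)methyl]cyclohex-2-en-1-one | O=C1C=C[C@](C)(C=C)[C@@H](CO[Si](C)(C)C(C)(C)C)C1
F9 | step 10 | allyl (5S,6S)-2-[(TBDPS-oxy)methyl]-5-methyl-5-(4-methylpent-3-en-1-yl)-6-[(TBS-oxy)methyl]cyclohepta-1,6-dien-1-yl carbonate | C=CCOC(=O)OC1=C[C@H](CO[Si](C)(C)C(C)(C)C)[C@@](C)(CCC=C(C)C)CC=C1CO[Si](c1ccccc1)(c1ccccc1)C(C)(C)C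
F10 | step 16 | (5S,6R,7R)-2-[(TBDPS-oxy)methyl]-6-[(E)-2-iodoethenyl]-5-methyl-5-(4-methylpent-3-en-1-yl)-7-(2-oxopropyl)cyclohept-2-en-1-one | CC(=O)C[C@H]1C(=O)C(CO[Si](c2ccccc2)(c2ccccc2)C(C)(C)C)=CC[C@](C)(CCC=C(C)C)[C@H]1/C=C/I
A1 | alternative 1 | 2-(trimethylsilyl)ethyl (4Z,7S,8E)-7-methyl-7-(4-methylpent-3-en-1-yl)-10,10-bis[(3-methylbut-2-enoyl)oxy]-3-oxo-4-[(TBS-oxy)methyl]deca-4,8-dienoate | C[Si](C)(C)CCOC(=O)CC(=O)/C(CO[Si](C)(C)C(C)(C)C)=C\C[C@](C)(CCC=C(C)C)/C=C/C(OC(=O)C=C(C)C)OC(=O)C=C(C)C
A2 | alternative 1 | 2-(trimethylsilyl)ethyl (1R,6S,7S)-6-methyl-6-(4-methylpent-3-en-1-yl)-7-{(E)-2-[(3-methylbut-2-enoyl)oxy]ethenyl}-2-oxo-3-[(TBS-oxy)methyl]cyclohept-3-ene-1-carboxylate | C[Si](C)(C)CCOC(=O)[C@H]1C(=O)C(CO[Si](C)(C)C(C)(C)C)=CC[C@](C)(CCC=C(C)C)[C@H]1/C=C/OC(=O)C=C(C)C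
A3 | alternative 2 | methyl (1R,2R)-2-[(Z)-2,6-dimethylhepta-1,5-dien-1-yl]-1-[(E)-3-(TBS-oxy)prop-1-en-1-yl]cyclopropane-1-carboxylate (alkenyl groups cis) | COC(=O)[C@@]1(/C=C/CO[Si](C)(C)C(C)(C)C)C[C@@H]1/C=C(/C)CCC=C(C)C
A4 | alternative 2 | methyl (3S,4S)-4-methyl-4-(4-methylpent-3-en-1-yl)-3-[(TBS-oxy)methyl]cyclohepta-1,5-diene-1-carboxylate | COC(=O)C1=C[C@H](CO[Si](C)(C)C(C)(C)C)[C@@](C)(CCC=C(C)C)C=CC1
A5 | alternative 3 | (5R,6S,7E)-5-methyl-5-(4-methylpent-3-en-1-yl)-9-oxo-6-[(TBS-oxy)methyl]dec-7-enal | CC(=O)/C=C/[C@H](CO[Si](C)(C)C(C)(C)C)[C@@](C)(CCC=C(C)C)CCCC=O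
A6 | alternative 3 | (2R,3S,4R)-4-methyl-4-(4-methylpent-3-en-1-yl)-2-(2-oxopropyl)-3-[(TBS-oxy)methyl]cycloheptan-1-one | CC(=O)C[C@H]1C(=O)CCC[C@](C)(CCC=C(C)C)[C@H]1CO[Si](C)(C)C(C)(C)C
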